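**Retrosynthetic overview**

- The flavone is traced back to its 3-bromo-7-O-benzyl derivative 21, from which one hydrogenolysis removes both groups. Compound 21 is traced back to the 2-aryl-3-silyloxybenzofuran 17 by excising C3, which is put in as a CBr2 unit from bromoform.
- The structural feature used: in ring C, C3 is a single CH held between C2 (which carries O1 and ring B) and the C4 carbonyl. Without it, ring C is the furan ring of a benzofuran-3-ol whose C2=C3 bond is a doubly oxygenated, strongly nucleophilic enol ether.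
- Compound 17 comes from coumaranone 16, closed by Friedel-Crafts acylation of aryloxy acid 14 at the one free position of ring A; 14 comes from phenol 11 and bromo ester 12.
- Phenol 11 comes from syringol by benzylation, symmetric 4,6-dibromination and two bromine-to-oxygen exchanges separated by a methylation, so no regiochemical choice arises.
- Ring order: rings A and B are bought; the five-membered oxygen heterocycle is closed in step 8 and enlarged to the six-membered ring C in step 10.

Key step: step 10

Remark on the chemistry: compounds 13 to 16 and 19 carry the centre derived from the racemic bromo ester and are racemic. That centre becomes sp2 in 17 and the target is achiral, so no stereocontrol is needed.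

**Route**

Step 1
Reactants: 1 2,6-dimethoxyphenol (syringol); 2 benzyl bromide
Product: 3 2-(benzyloxy)-1,3-dimethoxybenzene
Conditions: BnBr, K2CO3, DMF, 60 °C
Reagents that add atoms: benzyl bromide (compound 2), BrCc1ccccc1
Why: Williamson ether synthesis; the reactive benzylic bromide should alkylate the hindered 2,6-disubstituted phenoxide cleanly.

Step 2
Reactants: 3 2-(benzyloxy)-1,3-dimethoxybenzene
Product: 4 3-(benzyloxy)-1,5-dibromo-2,4-dimethoxybenzene
Conditions: NBS (2.1 equiv), MeCN, 0 °C to rt, dark
Reagents that add atoms: N-bromosuccinimide, O=C1CCC(=O)N1Br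
Why: Electrophilic aromatic bromination; the out-of-plane central benzyloxy group donates little, so both brominations should go ortho and para to the flanking methoxy groups and give the symmetric dibromide, while polar non-radical conditions spare the benzylic CH2.

Step 3
Reactants: 4 3-(benzyloxy)-1,5-dibromo-2,4-dimethoxybenzene
Product: 7 3-(benzyloxy)-5-bromo-2,4-dimethoxyphenol, via aryllithium 5 (not isolated), via lithium aryltrimethoxyborate 6 (not isolated)
Conditions: n-BuLi (1.0 equiv), THF, −78 °C; B(OMe)3, −78 °C to 0 °C; AcOH, 30% aq. H2O2, 0 °C to rt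
Reagents that add atoms: n-butyllithium, [Li]CCCC (lithium of 5); trimethyl borate, COB(OC)OC (boron and methoxy groups of 6); hydrogen peroxide, OO (phenol oxygen of 7)
Why: Bromine-lithium exchange, borylation and oxidative aryl migration from boron to oxygen; the two bromines are equivalent, so one equivalent of n-BuLi at −78 °C should exchange only one, faster than any benzylic deprotonation.

Step 4
Reactants: 7 3-(benzyloxy)-5-bromo-2,4-dimethoxyphenol
Product: 8 3-(benzyloxy)-1-bromo-2,4,5-trimethoxybenzene
Conditions: MeI, K2CO3, acetone, reflux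
Reagents that add atoms: iodomethane, CI
Why: Williamson O-methylation of a phenol; no other nucleophilic site is present.

Step 5
Reactants: 8 3-(benzyloxy)-1-bromo-2,4,5-trimethoxybenzene
Product: 11 3-(benzyloxy)-2,4,5-trimethoxyphenol, via aryllithium 9 (not isolated), via lithium aryltrimethoxyborate 10 (not isolated)
Conditions: n-BuLi (1.05 equiv), THF, −78 °C; B(OMe)3, −78 °C to 0 °C; AcOH, 30% aq. H2O2, 0 °C to rt
Reagents that add atoms: n-butyllithium, [Li]CCCC (lithium of 9); trimethyl borate, COB(OC)OC (boron and methoxy groups of 10); hydrogen peroxide, OO (phenol oxygen of 11)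
Why: The same bromine-lithium exchange, borylation and oxidation sequence on the single remaining bromide should place the hydroxyl group meta to the benzyloxy group with no regiochemical ambiguity.

Step 6
Reactants: 11 3-(benzyloxy)-2,4,5-trimethoxyphenol; 12 methyl 2-bromo-2-(4-methoxyphenyl)acetate (racemic)
Product: 13 methyl 2-[3-(benzyloxy)-2,4,5-trimethoxyphenoxy]-2-(4-methoxyphenyl)acetate (racemic)
Conditions: K2CO3, DMF, rt, Ar
Reagents that add atoms: methyl 2-bromo-2-(4-methoxyphenyl)acetate (compound 12), COC(=O)C(Br)c1ccc(OC)cc1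
Why: SN2 displacement (Williamson type) of the activated benzylic α-bromo ester by the phenoxide; the new stereocentre forms racemic and is erased in step 9.

Step 7
Reactants: 13 methyl 2-[3-(benzyloxy)-2,4,5-trimethoxyphenoxy]-2-(4-methoxyphenyl)acetate
Product: 14 2-[3-(benzyloxy)-2,4,5-trimethoxyphenoxy]-2-(4-methoxyphenyl)acetic acid (racemic)
Conditions: LiOH, THF/MeOH/H2O, rt; then 1 M HCl to pH 3
Reagents that add atoms: lithium hydroxide, [Li+].[OH-]
Why: Ester saponification; aryl ethers and the benzyl ether are inert to aqueous hydroxide and brief dilute acid.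

Step 8
Reactants: 14 2-[3-(benzyloxy)-2,4,5-trimethoxyphenoxy]-2-(4-methoxyphenyl)acetic acid
Product: 16 6-(benzyloxy)-4,5,7-trimethoxy-2-(4-methoxyphenyl)-1-benzofuran-3(2H)-one (racemic), via mixed trifluoroacetic anhydride 15 (not isolated)
Conditions: (CF3CO)2O (3 equiv), CH2Cl2, 0 °C to rt, Ar; aq. NaHCO3 work-up; used at once
Reagents that add atoms: trifluoroacetic anhydride, O=C(OC(=O)C(F)(F)F)C(F)(F)F (trifluoroacetyl group of 15 only)
Why: Intramolecular Friedel-Crafts acylation through the mixed anhydride onto the only unsubstituted carbon of ring A, which is ortho to the aryloxy oxygen and to a methoxy group and para to the benzyloxy group; no Lewis acid is used that could cleave the benzyl ether.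

Step 9
Reactants: 16 6-(benzyloxy)-4,5,7-trimethoxy-2-(4-methoxyphenyl)-1-benzofuran-3(2H)-one
Product: 17 tert-butyl{[6-(benzyloxy)-4,5,7-trimethoxy-2-(4-methoxyphenyl)-1-benzofuran-3-yl]oxy}dimethylsilane
Conditions: TBSOTf (1.3 equiv), Et3N (2 equiv), CH2Cl2, 0 °C, Ar
Reagents that add atoms: tert-butyldimethylsilyl trifluoromethanesulfonate, CC(C)(C)[Si](C)(C)OS(=O)(=O)C(F)(F)F
Why: Soft enolisation and O-silylation of a ketone whose C2-H is benzylic, α to the carbonyl and α to oxygen; O-silylation should be favoured because it aromatises the furan ring.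

Step 10
Reactants: 17 tert-butyl{[6-(benzyloxy)-4,5,7-trimethoxy-2-(4-methoxyphenyl)-1-benzofuran-3-yl]oxy}dimethylsilane; 18 bromoform
Product: 21 7-(benzyloxy)-3-bromo-5,6,8-trimethoxy-2-(4-methoxyphenyl)-4H-chromen-4-one, via dibromocyclopropane adduct 19 (not isolated), via silyloxyflavylium bromide 20 (not isolated)
Conditions: CHBr3 (2 equiv), KOtBu (2.5 equiv, added in portions), toluene/hexane, −30 °C to rt, Ar; then H2O
Reagents that add atoms: bromoform (compound 18), BrC(Br)Br
Why: Proposed new method: dibromocarbene, formed by α-elimination from bromoform with KOtBu, should add as an electrophile to the C2=C3 bond of 17, which bears O1 on one carbon and the silyloxy group on the other and is the most electron-rich π bond present, to give the ring-fused gem-dibromocyclopropane 19. The ring-fusion bond of 19 (the former C2-C3 bond) should then open in a disrotatory two-electron electrocyclic process with departure of the endo bromide; this turns the five-membered ring into ring C by one-carbon insertion (a ring expansion, not a cyclisation of a chain) and gives the aromatic 3-bromo-4-silyloxyflavylium ion 20, stabilised by O1, the silyloxy oxygen and the anisyl ring. Transfer of the silyl group from oxygen to bromide, or its hydrolysis at work-up, should unmask the C4 carbonyl and give 21. The closest known reactions are the Ciamician-Dennstedt expansion of indoles to 3-haloquinolines, the dihalocarbene expansion of cyclic silyl enol ethers to ring-enlarged 2-haloenones and the opening of benzofuran-dihalocarbene adducts to 3-halochromenes; running this on a 3-silyloxybenzofuran to reach the flavone oxidation level directly is the untested part. No stereocentre is formed in 21, since both cyclopropane stereocentres of 19 become sp2 carbons. Two selectivities are required, carbene attack on the enol ether π bond in preference to the arenes and fragmentation of the ring-fusion bond instead of an external one; ring A is fully substituted, ring B and the benzyl group are much weaker nucleophiles, and only the internal opening leads to an aromatic pyrylium cation.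

Step 11
Reactants: 21 7-(benzyloxy)-3-bromo-5,6,8-trimethoxy-2-(4-methoxyphenyl)-4H-chromen-4-one
Product: 22 7-hydroxy-5,6,8-trimethoxy-2-(4-methoxyphenyl)-4H-chromen-4-one (7-hydroxy-4',5,6,8-tetramethoxyflavone)
Conditions: H2 (1 atm), 10% Pd/C, NaOAc, EtOAc/MeOH, rt
Reagents that add atoms: none
Why: Catalytic hydrogenolysis should cleave the vinylic C-Br bond (hydrodehalogenation, with acetate taking up HBr) and the aryl benzyl ether in one operation, while the conjugated C2=C3 bond of the chromone resists hydrogenation at 1 atm.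

**Compound list**

1 | 2,6-dimethoxyphenol (syringol) | COc1cccc(OC)c1O | starting material
2 | benzyl bromide | BrCc1ccccc1 | starting material
3 | 2-(benzyloxy)-1,3-dimethoxybenzene | COc1cccc(OC)c1OCc1ccccc1 | intermediate
4 | 3-(benzyloxy)-1,5-dibromo-2,4-dimethoxybenzene | COc1c(Br)cc(Br)c(OC)c1OCc1ccccc1 | intermediate
5 | [3-(benzyloxy)-5-bromo-2,4-dimethoxyphenyl]lithium | [Li]c1cc(Br)c(OC)c(OCc2ccccc2)c1OC | intermediate (not isolated)
6 | lithium [3-(benzyloxy)-5-bromo-2,4-dimethoxyphenyl]trimethoxyborate | [Li+].CO[B-](OC)(OC)c1cc(Br)c(OC)c(OCc2ccccc2)c1OC | intermediate (not isolated)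
7 | 3-(benzyloxy)-5-bromo-2,4-dimethoxyphenol | COc1c(O)cc(Br)c(OC)c1OCc1ccccc1 | intermediate
8 | 3-(benzyloxy)-1-bromo-2,4,5-trimethoxybenzene | COc1cc(Br)c(OC)c(OCc2ccccc2)c1OC | intermediate
9 | [3-(benzyloxy)-2,4,5-trimethoxyphenyl]lithium | [Li]c1cc(OC)c(OC)c(OCc2ccccc2)c1OC | intermediate (not isolated)
10 | lithium [3-(benzyloxy)-2,4,5-trimethoxyphenyl]trimethoxyborate | [Li+].CO[B-](OC)(OC)c1cc(OC)c(OC)c(OCc2ccccc2)c1OC | intermediate (not isolated)
11 | 3-(benzyloxy)-2,4,5-trimethoxyphenol | COc1cc(O)c(OC)c(OCc2ccccc2)c1OC | intermediate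
12 | methyl 2-bromo-2-(4-methoxyphenyl)acetate (racemic) | COC(=O)C(Br)c1ccc(OC)cc1 | starting material
13 | methyl 2-[3-(benzyloxy)-2,4,5-trimethoxyphenoxy]-2-(4-methoxyphenyl)acetate (racemic) | COC(=O)C(Oc1cc(OC)c(OC)c(OCc2ccccc2)c1OC)c1ccc(OC)cc1 | intermediate
14 | 2-[3-(benzyloxy)-2,4,5-trimethoxyphenoxy]-2-(4-methoxyphenyl)acetic acid (racemic) | OC(=O)C(Oc1cc(OC)c(OC)c(OCc2ccccc2)c1OC)c1ccc(OC)cc1 | intermediate
15 | 2-[3-(benzyloxy)-2,4,5-trimethoxyphenoxy]-2-(4-methoxyphenyl)acetic trifluoroacetic anhydride (racemic) | O=C(OC(=O)C(F)(F)F)C(Oc1cc(OC)c(OC)c(OCc2ccccc2)c1OC)c1ccc(OC)cc1 | intermediate (not isolated)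
16 | 6-(benzyloxy)-4,5,7-trimethoxy-2-(4-methoxyphenyl)-1-benzofuran-3(2H)-one (racemic) | COc1ccc(cc1)C1Oc2c(OC)c(OCc3ccccc3)c(OC)c(OC)c2C1=O | intermediate
17 | tert-butyl{[6-(benzyloxy)-4,5,7-trimethoxy-2-(4-methoxyphenyl)-1-benzofuran-3-yl]oxy}dimethylsilane | COc1ccc(cc1)-c1oc2c(OC)c(OCc3ccccc3)c(OC)c(OC)c2c1O[Si](C)(C)C(C)(C)C | intermediate
18 | bromoform | BrC(Br)Br | starting material
19 | tert-butyl{[4-(benzyloxy)-1,1-dibromo-3,5,6-trimethoxy-1a-(4-methoxyphenyl)-1,1a-dihydro-6bH-cyclopropa[b][1]benzofuran-6b-yl]oxy}dimethylsilane (racemic, cis-fused; the gem-dibromocyclopropane across the former C2-C3 bond of 17) | COc1ccc(cc1)C12Oc3c(OC)c(OCc4ccccc4)c(OC)c(OC)c3C1(O[Si](C)(C)C(C)(C)C)C2(Br)Br | intermediate (not isolated)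
20 | 7-(benzyloxy)-3-bromo-4-{[tert-butyl(dimethyl)silyl]oxy}-5,6,8-trimethoxy-2-(4-methoxyphenyl)chromenylium bromide | COc1ccc(cc1)-c1[o+]c2c(OC)c(OCc3ccccc3)c(OC)c(OC)c2c(O[Si](C)(C)C(C)(C)C)c1Br.[Br-] | intermediate (not isolated)
21 | 7-(benzyloxy)-3-bromo-5,6,8-trimethoxy-2-(4-methoxyphenyl)-4H-chromen-4-one | COc1ccc(cc1)-c1oc2c(OC)c(OCc3ccccc3)c(OC)c(OC)c2c(=O)c1Br | intermediate
22 | 7-hydroxy-5,6,8-trimethoxy-2-(4-methoxyphenyl)-4H-chromen-4-one (7-hydroxy-4',5,6,8-tetramethoxyflavone) | COc1ccc(-c2cc(=O)c3c(OC)c(OC)c(O)c(OC)c3o2)cc1 | target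

**Step count**

Total steps: 11. Longest linear sequence: 11 steps (from syringol 1 to target 22).

**Steps most likely to fail, with fallbacks**

1. Step 10 (proposed new method). Carbene addition to the hindered tetrasubstituted bond may be too slow, tert-butoxide may remove the silyl group before cyclopropanation, or the base may degrade the bromoflavone by ring contraction. The fallback uses known flavone chemistry, sets out from phenol 11 and returns at target 22. C-Acetylation of 11 at its free ortho position with Ac2O and BF3·OEt2 at rt should give 1-[4-(benzyloxy)-2-hydroxy-3,5,6-trimethoxyphenyl]ethan-1-one F1. Claisen-Schmidt condensation of this with 4-methoxybenzaldehyde (KOH, EtOH, rt) should give (2E)-1-[4-(benzyloxy)-2-hydroxy-3,5,6-trimethoxyphenyl]-3-(4-methoxyphenyl)prop-2-en-1-one F2. Oxidative cyclisation with catalytic I2 in DMSO at 120 °C should give 7-(benzyloxy)-5,6,8-trimethoxy-2-(4-methoxyphenyl)-4H-chromen-4-one F3. Hydrogenolysis (H2, 10% Pd/C, EtOAc/MeOH) then gives 22.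

2. Step 8. The activated acyl species may lose carbon monoxide to give a stabilised aryloxy(aryl)methyl cation, the acid may cleave the benzyl ether, or the coumaranone may autoxidise at C2 during isolation. The fallback reverses the order of bond formation, sets out from phenol 11 and returns at coumaranone 16. C-Acylation of 11 with 4-methoxyphenylacetic acid in BF3·OEt2 at 60 °C should give 1-[4-(benzyloxy)-2-hydroxy-3,5,6-trimethoxyphenyl]-2-(4-methoxyphenyl)ethan-1-one F4. α-Bromination with PhNMe3Br3 in THF at 0 °C should give 2-bromo-1-[4-(benzyloxy)-2-hydroxy-3,5,6-trimethoxyphenyl]-2-(4-methoxyphenyl)ethan-1-one F5. Intramolecular O-alkylation (5-exo-tet) with K2CO3 in acetone under argon closes the furanone ring to give 16.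

3. Step 11. The C2=C3 bond may be saturated once the bromine is gone, or bromide may poison the catalyst and stall benzyl cleavage. The fallback separates the two events and avoids hydrogen gas; it sets out from bromoflavone 21 and returns at target 22. Formate reduction catalysed by Pd(OAc)2 and PPh3 (HCO2H, Et3N, DMF, 60 °C) should remove the bromine and give 7-(benzyloxy)-5,6,8-trimethoxy-2-(4-methoxyphenyl)-4H-chromen-4-one F6, the same structure as F3. Transfer hydrogenolysis with 1,4-cyclohexadiene over 10% Pd/C in EtOH then cleaves the benzyl ether at low hydrogen concentration to give 22.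

**Further compounds**

F1 | step 10 | 1-[4-(benzyloxy)-2-hydroxy-3,5,6-trimethoxyphenyl]ethan-1-one | CC(=O)c1c(O)c(OC)c(OCc2ccccc2)c(OC)c1OC
F2 | step 10 | (2E)-1-[4-(benzyloxy)-2-hydroxy-3,5,6-trimethoxyphenyl]-3-(4-methoxyphenyl)prop-2-en-1-one | COc1ccc(/C=C/C(=O)c2c(O)c(OC)c(OCc3ccccc3)c(OC)c2OC)cc1
F3 | step 10 | 7-(benzyloxy)-5,6,8-trimethoxy-2-(4-methoxyphenyl)-4H-chromen-4-one | COc1ccc(cc1)-c1cc(=O)c2c(OC)c(OC)c(OCc3ccccc3)c(OC)c2o1
F4 | step 8 | 1-[4-(benzyloxy)-2-hydroxy-3,5,6-trimethoxyphenyl]-2-(4-methoxyphenyl)ethan-1-one | COc1ccc(CC(=O)c2c(O)c(OC)c(OCc3ccccc3)c(OC)c2OC)cc1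
F5 | step 8 | 2-bromo-1-[4-(benzyloxy)-2-hydroxy-3,5,6-trimethoxyphenyl]-2-(4-methoxyphenyl)ethan-1-one (racemic) | COc1ccc(C(Br)C(=O)c2c(O)c(OC)c(OCc3ccccc3)c(OC)c2OC)cc1
F6 | step 11 | 7-(benzyloxy)-5,6,8-trimethoxy-2-(4-methoxyphenyl)-4H-chromen-4-one | COc1ccc(cc1)-c1cc(=O)c2c(OC)c(OC)c(OCc3ccccc3)c(OC)c2o1
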